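## Structural features

The target is a 3-hydroxyisoflavanone: a chroman-4-one (ring A fused to the oxygen heterocycle, ring C) that carries aryl ring B and a hydroxyl group on C3. C3 is the only stereocentre, a fully substituted carbinol carbon of R configuration between the C4 ketone and the C2 methylene ether, so there is no neighbouring stereocentre and the task is absolute control at a quaternary carbon. Ring A is a phloroglucinol unit (O1, 5-OH, 7-OH) with a prenyl group on C6 between the two phenols. Ring B is a 1,2,3,4-tetrasubstituted resorcinol with C3 on C1', methoxy on C2', prenyl on C3' and hydroxyl on C4'. The fragile parts are the two trisubstituted alkenes, each ortho to a phenol (acid closes chromans; hydrogenation, ozone and late electrophilic halogenation are excluded), the tertiary α-ketol (base opens α-ketol and retro-benzoin pathways) and the electron-rich rings. The real difficulty is twofold: the quaternary C3–O centre as one enantiomer, and the crowded ring B, whose prenyl group sits between two oxygens that must be told apart (OMe at C2', OH at C4'). The key step uses the C1'(carbon)–C2'(oxygen)–C3'(carbon)–C4'(oxygen) sequence of ring B with hydrogen on C5' and C6'. A 4-substituted cyclobutenone supplies C1', C2', C5' and C6', its carbonyl becoming the free C2' hydroxyl, and a 1-siloxyalkyne supplies C3' with its prenyl group and C4' with its silyloxy group, so the two oxygens arrive already differentiated.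

## Logic of the disconnections

38 to 36. Only O–Si bonds (at C3 and C4') and O–CH2OMe bonds (at C5 and C7) are cut. The phenols and the tertiary alcohol must be masked to survive an aryllithium. The forward demand is an acid mild enough to leave both prenyl groups alone.

36 to 34. The C4–C4a bond is cut, opening ring C to an ester on C3 and a bromide on C4a. This leaves rings A and B joined only through O1–C2–C3 and reduces the ketone to a spectator ester. The forward step needs halogen–lithium exchange to outrun attack on the ester; C3 has no hydrogen and cannot epimerise.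

34 to 33. The O–CH3 bond at C2' is cut. In 33 this oxygen is the only free hydroxyl, so no selectivity problem arises. The forward step must not move the silyl groups.

33 to 23 and 28. The C2'–C3' and C4'–C5' bonds are cut and C1'–C2' is reorganised, which removes ring B as an aromatic ring. The cut is made here because the substitution pattern matches what a vinylketene and a polarised ynol ether give, and it delivers the two ring B oxygens in different states. The gain is that a crowded arene becomes a four-membered ring plus an alkyne. The forward step needs one regiochemistry of ketene–alkyne addition, a capped C3 oxygen and a thermally stable remainder.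

28 to 25, then to 4 and 24. The O–Si and C1–O bonds of the ynol ether are cut back to a terminal alkyne, then the allyl–propargyl C–C bond. Two commercial pieces result. The forward steps need clean oxidation of an acetylide and SN2 rather than SN2' coupling.

23 to 21, then to 17 and 18. First a carbonyl transposition (C–O bonds only), then the two ring bonds made by ketene–alkyne [2+2] addition. The four-membered ring collapses to a CH2CO2H arm on the stereocentre. The forward steps need ketene generation without acid, and hydride that reduces the ring carbonyl but not the ester.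

17 to 16, 15, then to 10 and 13 (13 from 11). The acyl–sulfur and O–Si bonds are cut, then the C3–CH2 bond of an aldol addition to an α-keto ester. This is where the stereocentre is removed, leaving two achiral partners and two carboxyl termini that differ (thioester and methyl ester). The forward step needs catalyst-controlled attack on one face of the ketone.

10 to 8 and 9. The O1–C2 ether bond is cut. This separates ring A from the three-carbon keto ester. The forward step needs O-alkylation of the phenol without self-condensation of the keto ester.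

8 to 7, 6, then 3 and 4, then 2 and 1. In turn: the C–Br bond, the O–Si bond, the aryl–prenyl C–C bond, the O–Si bond again and two O–CH2OMe bonds. Each cut removes one substituent until a symmetrical triol remains. The forward steps need metalation only between the two acetal oxygens and bromination only ortho to the free phenol.

## Other disconnections considered

Alternative 1: The C3–O and C4–O bonds are cut together as an oxirane, leading back to the (E)-2,3-diarylallyl alcohol A1 (aryl groups cis). The forward key step is a Sharpless epoxidation (Ti(OiPr)4, D-(−)-diethyl tartrate, tert-butyl hydroperoxide) giving epoxy alcohol A2. In its favour: A1 belongs to the well-behaved class of allylic alcohols with the C3 substituent trans to the hydroxymethyl group, the reagent recognises only the allylic alcohol and not the prenyl alkenes, and both rings come from simple arenes. Against it here: A2 is a stilbene oxide whose C4 carries a 2,4,6-trioxygenated aryl group, so ionisation at C4 under the Lewis-acidic titanium conditions and Meinwald-type shifts threaten the product. The alkene with two ortho-substituted aryl groups cis to each other is hindered and needs its own geometric control. After the key step, ring C must still be closed from O1 to C2 and C4 raised to the ketone by epoxide opening and oxidation. On absolute stereocontrol this alternative is the better of the two, because the epoxidation has a broader record than a copper–bisoxazoline aldol on an untried keto ester. On structure it needs ring B prefabricated with its 1,2,3,4-pattern, which the chosen plan gets from the mechanism. On step economy the two are roughly equal once the steps after A2 are counted.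

Alternative 2: The O1–C8a bond is cut, leading back to fluoro ketone A3 with the C3 stereocentre in place and the tertiary oxygen capped. The forward key step uses K2CO3 or Cs2CO3: the primary C2 alkoxide displaces fluoride ortho to the ketone through a Meisenheimer adduct and closes ring C to A4. In its favour: a six-membered closure under mild base with no organometallic reagent, and a quaternary C3 that cannot epimerise. Against it here: the tertiary hydroxyl must be protected selectively beforehand, or it closes a five-membered benzofuranone instead. The α-oxygenated ketone is exposed to base. A fluorinated, prenylated phloroglucinol and a complete ring B must both be prepared. The key step does not address C3, which would need a separate asymmetric oxidation. On the ring closure itself this alternative is probably the more dependable, compared with the organolithium acylation of the chosen plan. On the stereocentre the two are equal, since both set it in a separate step. On ring B the chosen plan is stronger, and the step counts are similar.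

Alternative 3: The C3–C4 bond is cut, leading back to keto aldehyde A5, made by one O-alkylation of a ring A salicylaldehyde with a ring B phenacyl bromide. The forward key step uses a chiral aminoindanol-derived triazolium salt and a mild base: the Breslow intermediate of the aldehyde adds to the tethered ketone and gives A6. In its favour: ring C, the C3–C4 bond and the stereocentre are made in one catalytic step, with close analogy in the formation of 3-hydroxychroman-4-ones. Against it here: the aldehyde lies between two oxygens on a very electron-rich ring, so the acyl anion equivalent forms slowly. The ketone is ortho-methoxylated and electron-rich, so it is a weak acceptor. Base can divert A5 into Rap–Stoermer-type aldol condensation to a 2-aroylbenzofuran. Enantioselectivity on so hindered a pair is open. On step economy, and in making the stereocentre and ring C together, this alternative is clearly the better. Structurally it still needs ring B built separately. Mechanistically its risk is reactivity, whereas the risk of the chosen plan is the lifetime of a reactive ketene.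

Key step: step 15

Remark: ArO stands for 2-bromo-3,5-bis(methoxymethoxy)-4-(3-methylbut-2-en-1-yl)phenoxy in the names below.
Remark: 23 and 33 carry the same spatial arrangement at C3 as 38 (descriptor R from 15 onward); the ring carbon of 21–23 is an irrelevant epimer mixture.
Assumption: keto ester 10 binds copper through its ketone and ester oxygens as a simple pyruvate does, so the (S,S)-ligand exposes the si face; if the sense is reversed, the enantiomeric ligand is used.
Remark: the precursor design (methyl ester, triethylsilyl ether, bromide) is kept; 23 is used fresh and added slowly to excess 28.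

## Route

Step 1
Reactants: 1 phloroglucinol
Product: 2 3,5-bis(methoxymethoxy)phenol
Conditions: MOMCl (2.1 equiv), i-Pr2NEt, DMF, 0 °C → rt
Reagents that add atoms: chloromethyl methyl ether, COCCl
Why: Statistical acetalisation of a symmetrical triol; the bis-ether is separated from the mono- and tris-ethers and the mono-ether can be recycled.

Step 2
Reactants: 2 3,5-bis(methoxymethoxy)phenol
Product: 3 [3,5-bis(methoxymethoxy)phenoxy]tri(propan-2-yl)silane
Conditions: TIPSCl, imidazole, DMF, rt
Reagents that add atoms: chlorotri(propan-2-yl)silane, CC(C)[Si](Cl)(C(C)C)C(C)C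
Why: Standard silylation of a phenol; the bulky silyl ether resists butyllithium and does not direct metalation.

Step 3
Reactants: 3 [3,5-bis(methoxymethoxy)phenoxy]tri(propan-2-yl)silane; 4 prenyl bromide (1-bromo-3-methylbut-2-ene)
Product: 6 [3,5-bis(methoxymethoxy)-4-(3-methylbut-2-enyl)phenoxy]tri(propan-2-yl)silane, via aryllithium 5 (not isolated)
Conditions: n-BuLi, THF, 0 °C; CuI (10 mol%), 4, −78 → 0 °C
Reagents that add atoms: none
Why: Directed ortho-metalation occurs at the carbon flanked by both methoxymethoxy groups, and copper-mediated allylation gives the linear prenyl product.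

Step 4
Reactants: 6 [3,5-bis(methoxymethoxy)-4-(3-methylbut-2-enyl)phenoxy]tri(propan-2-yl)silane
Product: 7 3,5-bis(methoxymethoxy)-4-(3-methylbut-2-enyl)phenol
Conditions: TBAF, THF, 0 °C
Reagents that add atoms: none
Why: Fluoride cleaves the aryl silyl ether; acetals and alkene are inert.

Step 5
Reactants: 7 3,5-bis(methoxymethoxy)-4-(3-methylbut-2-enyl)phenol
Product: 8 2-bromo-3,5-bis(methoxymethoxy)-4-(3-methylbut-2-enyl)phenol
Conditions: NBS (1.0 equiv), CH2Cl2, −78 °C
Reagents that add atoms: N-bromosuccinimide, O=C1CCC(=O)N1Br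
Why: Electrophilic bromination of the free phenol at one of its two equivalent ortho positions (para is blocked) should be much faster at low temperature than attack on the prenyl alkene.

Step 6
Reactants: 8 2-bromo-3,5-bis(methoxymethoxy)-4-(3-methylbut-2-enyl)phenol; 9 methyl bromopyruvate (methyl 3-bromo-2-oxopropanoate)
Product: 10 methyl 3-ArO-2-oxopropanoate
Conditions: K2CO3, acetone, 0 °C → rt
Reagents that add atoms: none
Why: Williamson O-alkylation at a carbonyl-activated primary bromide; the keto ester is dried azeotropically before use.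

Step 7
Reactants: 11 S-tert-butyl ethanethioate
Product: 13 1-(tert-butylsulfanyl)-1-(trimethylsilyloxy)ethene, via lithium enolate 12 (not isolated)
Conditions: LDA, THF, −78 °C; TMSCl, −78 °C → rt
Reagents that add atoms: chlorotrimethylsilane, C[Si](C)(C)Cl
Why: Kinetic enolisation of the thioester and O-silylation give the silyl ketene acetal.

Step 8
Reactants: 10 methyl 3-ArO-2-oxopropanoate; 13 1-(tert-butylsulfanyl)-1-(trimethylsilyloxy)ethene
Product: 15 methyl (2R)-2-(ArO-methyl)-4-(tert-butylsulfanyl)-2-hydroxy-4-oxobutanoate, via trimethylsilyl ether 14 (not isolated)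
Conditions: Cu(OTf)2 (10 mol%), 2,2'-(propane-2,2-diyl)bis[(4S)-4-tert-butyl-4,5-dihydrooxazole] (11 mol%), THF, −78 °C; then 1 M HCl, THF, 0 °C (brief)
Reagents that add atoms: none
Why: Catalytic enantioselective Mukaiyama aldol addition to an α-keto ester; the keto ester chelates copper through both carbonyl oxygens in the plane of the C2-symmetric ligand, one tert-butyl group screens the re face, and si-face attack gives the R carbinol.

Step 9
Reactants: 15 methyl (2R)-2-(ArO-methyl)-4-(tert-butylsulfanyl)-2-hydroxy-4-oxobutanoate
Product: 16 methyl (2R)-2-(ArO-methyl)-4-(tert-butylsulfanyl)-4-oxo-2-(triethylsilyloxy)butanoate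
Conditions: TESOTf (1.3 equiv), 2,6-lutidine, CH2Cl2, −78 °C
Reagents that add atoms: triethylsilyl trifluoromethanesulfonate, CC[Si](CC)(CC)OS(=O)(=O)C(F)(F)F
Why: Silyl triflate caps the hindered tertiary alcohol at low temperature before the aryl acetals are touched; this blocks retro-aldol cleavage and later ketene trapping.

Step 10
Reactants: 16 methyl (2R)-2-(ArO-methyl)-4-(tert-butylsulfanyl)-4-oxo-2-(triethylsilyloxy)butanoate
Product: 17 (3R)-3-(ArO-methyl)-4-methoxy-4-oxo-3-(triethylsilyloxy)butanoic acid
Conditions: AgNO3, 2,6-lutidine, THF–H2O (4:1), rt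
Reagents that add atoms: water, O
Why: Thiophilic silver activates only the thioester for hydrolysis; the hindered methyl ester, silyl ether and acetals stay under buffered neutral conditions.

Step 11
Reactants: 17 (3R)-3-(ArO-methyl)-4-methoxy-4-oxo-3-(triethylsilyloxy)butanoic acid; 18 ethoxyacetylene
Product: 21 methyl (2R)-3-ArO-2-(2-ethoxy-4-oxocyclobut-2-en-1-yl)-2-(triethylsilyloxy)propanoate, via acid chloride 19 (not isolated), via ketene 20 (not isolated)
Conditions: 1-chloro-N,N,2-trimethylprop-1-en-1-amine, CH2Cl2, 0 °C; then 18 (3 equiv), Et3N, 0 → 35 °C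
Reagents that add atoms: none
Why: Acid chloride formation without free acid, dehydrochlorination to the aldoketene and ketene–ynol ether [2+2] cycloaddition, with the ketene carbonyl carbon bonding to the unsubstituted alkyne carbon.

Step 12
Reactants: 21 methyl (2R)-3-ArO-2-(2-ethoxy-4-oxocyclobut-2-en-1-yl)-2-(triethylsilyloxy)propanoate
Product: 23 methyl (2R)-3-ArO-2-(4-oxocyclobut-2-en-1-yl)-2-(triethylsilyloxy)propanoate, via cyclobutenol 22 (not isolated)
Conditions: NaBH4, CeCl3·7H2O, MeOH, −40 °C; then 0.5 M HCl, THF, 0 °C
Reagents that add atoms: water, O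
Why: Luche 1,2-reduction of the strained vinylogous ester spares the hindered methyl ester; acid then ionises the allylic alcohol to an ethoxy-stabilised cation that water captures at the ethoxy carbon (Stork–Danheiser transposition), placing the substituent next to the new carbonyl.

Step 13
Reactants: 4 prenyl bromide (1-bromo-3-methylbut-2-ene); 24 ethynylmagnesium bromide
Product: 25 5-methylhex-4-en-1-yne
Conditions: CuCl (5 mol%), THF, 0 °C → rt
Reagents that add atoms: none
Why: Copper-catalysed coupling of an alkynyl Grignard reagent with an allylic bromide; the disubstituted alkene terminus disfavours SN2' attack.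

Step 14
Reactants: 25 5-methylhex-4-en-1-yne
Product: 28 triisopropyl[(5-methylhex-4-en-1-yn-1-yl)oxy]silane, via lithium acetylide 26 (not isolated), via lithium ynolate 27 (not isolated)
Conditions: n-BuLi, THF, −78 °C; t-BuOOLi (from t-BuOOH, LiN(SiMe3)2), −78 → 0 °C; TIPSOTf, −78 → 0 °C
Reagents that add atoms: tert-butyl hydroperoxide, CC(C)(C)OO; triisopropylsilyl trifluoromethanesulfonate, CC(C)[Si](OS(=O)(=O)C(F)(F)F)(C(C)C)C(C)C
Why: Electrophilic oxygenation of the acetylide by the lithium peroxide gives the ynolate, which the bulky silyl triflate traps on oxygen; no metal catalyst is present, so the peroxide leaves the alkene alone.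

Step 15
Reactants: 23 methyl (2R)-3-ArO-2-(4-oxocyclobut-2-en-1-yl)-2-(triethylsilyloxy)propanoate; 28 triisopropyl[(5-methylhex-4-en-1-yn-1-yl)oxy]silane
Product: 33 methyl (2R)-3-ArO-2-[2-hydroxy-3-(3-methylbut-2-enyl)-4-(triisopropylsilyloxy)phenyl]-2-(triethylsilyloxy)propanoate, via vinylketene 29 (not isolated), via vinylcyclobutenone 30 (not isolated), via dienylketene 31 (not isolated), via cyclohexadienone 32 (not isolated)
Conditions: 28 (2 equiv), toluene, 80 °C (slow addition of 23); then 110 °C
Reagents that add atoms: none
Why: Thermal conrotatory 4π opening of 23, with the bulky substituent turning outward, gives (E)-vinylketene 29, whose electrophilic ketene carbon bonds to the nucleophilic prenyl-bearing carbon of polarised 28 while the ketene α-carbon bonds to the silyloxy carbon, giving 30. A second 4π opening gives 31, and a 6π electrocyclisation joins the ketene carbon to the carbon that carried the stereogenic substituent, forming 32, which aromatises by tautomerisation. This is a Danheiser benzannulation of a cyclobutenone with a siloxyalkyne, the closest known reaction type. Six-membered ring B closes by disrotatory 6π electrocyclisation, the transient four-membered ring by [2+2] cycloaddition. No stereocentre is created; the quaternary C3 has no acidic hydrogen and is a spectator, and both ring-carbon epimers of 23 converge on 29. The regiochemistry needed (OH at C2', prenyl at C3', silyloxy at C4') follows from the alkyne polarisation; the triethylsilyl cap keeps the C3 oxygen from adding to the ketenes, and excess 28 limits ketene dimerisation and acylation of the product phenol.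

Step 16
Reactants: 33 methyl (2R)-3-ArO-2-[2-hydroxy-3-(3-methylbut-2-enyl)-4-(triisopropylsilyloxy)phenyl]-2-(triethylsilyloxy)propanoate
Product: 34 methyl (2R)-3-ArO-2-[2-methoxy-3-(3-methylbut-2-enyl)-4-(triisopropylsilyloxy)phenyl]-2-(triethylsilyloxy)propanoate
Conditions: MeI, K2CO3, acetone, 40 °C
Reagents that add atoms: iodomethane, CI
Why: Williamson methylation of the only free phenol; the aryl triisopropylsilyl ether is stable to carbonate in an aprotic solvent, and any lactone formed from the phenol and ester is in equilibrium with the phenoxide that is methylated.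

Step 17
Reactants: 34 methyl (2R)-3-ArO-2-[2-methoxy-3-(3-methylbut-2-enyl)-4-(triisopropylsilyloxy)phenyl]-2-(triethylsilyloxy)propanoate
Product: 36 (3R)-2'-methoxy-5,7-bis(methoxymethoxy)-6,3'-bis(3-methylbut-2-enyl)-3-(triethylsilyloxy)-4'-(triisopropylsilyloxy)isoflavanone, via aryllithium 35 (not isolated)
Conditions: t-BuLi (2.1 equiv), THF, −95 → −20 °C; NH4Cl (aq)
Reagents that add atoms: none
Why: Parham cyclisation: bromine–lithium exchange is faster than addition to the hindered ester, and the aryllithium acylates intramolecularly through a six-membered transition state to a ketone with no enolisable position, so C3 is untouched.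

Step 18
Reactants: 36 (3R)-2'-methoxy-5,7-bis(methoxymethoxy)-6,3'-bis(3-methylbut-2-enyl)-3-(triethylsilyloxy)-4'-(triisopropylsilyloxy)isoflavanone
Product: 38 (3R)-3,5,7-trihydroxy-3-[4-hydroxy-2-methoxy-3-(3-methylbut-2-enyl)phenyl]-6-(3-methylbut-2-enyl)chroman-4-one, via phenol 37 (not isolated)
Conditions: TBAF, AcOH, THF, 0 °C; then HCl (1.25 M in MeOH), 35 °C
Reagents that add atoms: none
Why: Buffered fluoride removes the aryl silyl ether, then mild methanolic acid solvolyses the two aryl acetals and the triethylsilyl ether; the temperature is kept low to avoid acid cyclisation of the ortho-prenyl phenols.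

## Compound list

1 | phloroglucinol (benzene-1,3,5-triol) | Oc1cc(O)cc(O)c1 | starting material
2 | 3,5-bis(methoxymethoxy)phenol | COCOc1cc(O)cc(OCOC)c1 | intermediate
3 | [3,5-bis(methoxymethoxy)phenoxy]tri(propan-2-yl)silane | COCOc1cc(OCOC)cc(O[Si](C(C)C)(C(C)C)C(C)C)c1 | intermediate
4 | prenyl bromide (1-bromo-3-methylbut-2-ene) | CC(C)=CCBr | starting material
5 | [2,6-bis(methoxymethoxy)-4-(triisopropylsilyloxy)phenyl]lithium | [Li]c1c(OCOC)cc(O[Si](C(C)C)(C(C)C)C(C)C)cc1OCOC | intermediate
6 | [3,5-bis(methoxymethoxy)-4-(3-methylbut-2-enyl)phenoxy]tri(propan-2-yl)silane | CC(C)=CCc1c(OCOC)cc(O[Si](C(C)C)(C(C)C)C(C)C)cc1OCOC | intermediate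
7 | 3,5-bis(methoxymethoxy)-4-(3-methylbut-2-enyl)phenol | CC(C)=CCc1c(OCOC)cc(O)cc1OCOC | intermediate
8 | 2-bromo-3,5-bis(methoxymethoxy)-4-(3-methylbut-2-enyl)phenol | CC(C)=CCc1c(OCOC)cc(O)c(Br)c1OCOC | intermediate
9 | methyl bromopyruvate (methyl 3-bromo-2-oxopropanoate) | COC(=O)C(=O)CBr | starting material
10 | methyl 3-[2-bromo-3,5-bis(methoxymethoxy)-4-(3-methylbut-2-enyl)phenoxy]-2-oxopropanoate | COC(=O)C(=O)COc1cc(OCOC)c(CC=C(C)C)c(OCOC)c1Br | intermediate
11 | S-tert-butyl ethanethioate | CC(=O)SC(C)(C)C | starting material
12 | lithium 1-(tert-butylsulfanyl)ethenolate | [Li]OC(=C)SC(C)(C)C | intermediate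
13 | 1-(tert-butylsulfanyl)-1-(trimethylsilyloxy)ethene | C=C(O[Si](C)(C)C)SC(C)(C)C | intermediate
14 | methyl (2R)-2-(ArO-methyl)-4-(tert-butylsulfanyl)-4-oxo-2-(trimethylsilyloxy)butanoate | CC(C)(C)SC(=O)C[C@@](C(=O)OC)(O[Si](C)(C)C)COc1cc(OCOC)c(CC=C(C)C)c(OCOC)c1Br | intermediate
15 | methyl (2R)-2-(ArO-methyl)-4-(tert-butylsulfanyl)-2-hydroxy-4-oxobutanoate | CC(C)(C)SC(=O)C[C@@](C(=O)OC)(O)COc1cc(OCOC)c(CC=C(C)C)c(OCOC)c1Br | intermediate
16 | methyl (2R)-2-(ArO-methyl)-4-(tert-butylsulfanyl)-4-oxo-2-(triethylsilyloxy)butanoate | CC(C)(C)SC(=O)C[C@@](C(=O)OC)(O[Si](CC)(CC)CC)COc1cc(OCOC)c(CC=C(C)C)c(OCOC)c1Br | intermediate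
17 | (3R)-3-(ArO-methyl)-4-methoxy-4-oxo-3-(triethylsilyloxy)butanoic acid | OC(=O)C[C@@](C(=O)OC)(O[Si](CC)(CC)CC)COc1cc(OCOC)c(CC=C(C)C)c(OCOC)c1Br | intermediate
18 | ethoxyacetylene (ethoxyethyne) | CCOC#C | starting material
19 | methyl (2R)-2-(ArO-methyl)-4-chloro-4-oxo-2-(triethylsilyloxy)butanoate | ClC(=O)C[C@@](C(=O)OC)(O[Si](CC)(CC)CC)COc1cc(OCOC)c(CC=C(C)C)c(OCOC)c1Br | intermediate
20 | methyl (2R)-2-(ArO-methyl)-4-oxo-2-(triethylsilyloxy)but-3-enoate (ketene) | O=C=C[C@@](C(=O)OC)(O[Si](CC)(CC)CC)COc1cc(OCOC)c(CC=C(C)C)c(OCOC)c1Br | intermediate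
21 | methyl (2R)-3-ArO-2-(2-ethoxy-4-oxocyclobut-2-en-1-yl)-2-(triethylsilyloxy)propanoate, epimers at the ring carbon | CCOC1=CC(=O)C1[C@@](C(=O)OC)(O[Si](CC)(CC)CC)COc2cc(OCOC)c(CC=C(C)C)c(OCOC)c2Br | intermediate
22 | methyl (2R)-3-ArO-2-(2-ethoxy-4-hydroxycyclobut-2-en-1-yl)-2-(triethylsilyloxy)propanoate, ring stereoisomers | CCOC1=CC(O)C1[C@@](C(=O)OC)(O[Si](CC)(CC)CC)COc2cc(OCOC)c(CC=C(C)C)c(OCOC)c2Br | intermediate
23 | methyl (2R)-3-ArO-2-(4-oxocyclobut-2-en-1-yl)-2-(triethylsilyloxy)propanoate, epimers at the ring carbon | O=C1C=CC1[C@@](C(=O)OC)(O[Si](CC)(CC)CC)COc2cc(OCOC)c(CC=C(C)C)c(OCOC)c2Br | intermediate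
24 | ethynylmagnesium bromide | C#C[Mg]Br | starting material
25 | 5-methylhex-4-en-1-yne | CC(C)=CCC#C | intermediate
26 | (5-methylhex-4-en-1-yn-1-yl)lithium | CC(C)=CCC#C[Li] | intermediate
27 | lithium 5-methylhex-4-en-1-yn-1-olate | CC(C)=CCC#CO[Li] | intermediate
28 | triisopropyl[(5-methylhex-4-en-1-yn-1-yl)oxy]silane | CC(C)=CCC#CO[Si](C(C)C)(C(C)C)C(C)C | intermediate
29 | methyl (2R,3E)-2-(ArO-methyl)-6-oxo-2-(triethylsilyloxy)hexa-3,5-dienoate (vinylketene) | O=C=C/C=C/[C@@](C(=O)OC)(O[Si](CC)(CC)CC)COc1cc(OCOC)c(CC=C(C)C)c(OCOC)c1Br | intermediate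
30 | methyl (2R,3E)-2-(ArO-methyl)-4-[2-oxo-3-(3-methylbut-2-enyl)-4-(triisopropylsilyloxy)cyclobut-3-en-1-yl]-2-(triethylsilyloxy)but-3-enoate (vinylcyclobutenone) | O=C1C(CC=C(C)C)=C(O[Si](C(C)C)(C(C)C)C(C)C)C1/C=C/[C@@](C(=O)OC)(O[Si](CC)(CC)CC)COc2cc(OCOC)c(CC=C(C)C)c(OCOC)c2Br | intermediate
31 | methyl (2R)-2-(ArO-methyl)-7-(3-methylbut-2-enyl)-8-oxo-2-(triethylsilyloxy)-6-(triisopropylsilyloxy)octa-3,5,7-trienoate, C3=C4 trans, chain carbons cis across C5=C6 (dienylketene) | O=C=C(CC=C(C)C)/C(O[Si](C(C)C)(C(C)C)C(C)C)=C\C=C\[C@@](C(=O)OC)(O[Si](CC)(CC)CC)COc1cc(OCOC)c(CC=C(C)C)c(OCOC)c1Br | intermediate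
32 | methyl (2R)-3-ArO-2-[2-oxo-3-(3-methylbut-2-enyl)-4-(triisopropylsilyloxy)cyclohexa-3,5-dien-1-yl]-2-(triethylsilyloxy)propanoate (cyclohexadienone) | O=C1C(CC=C(C)C)=C(O[Si](C(C)C)(C(C)C)C(C)C)C=CC1[C@@](C(=O)OC)(O[Si](CC)(CC)CC)COc2cc(OCOC)c(CC=C(C)C)c(OCOC)c2Br | intermediate
33 | methyl (2R)-3-ArO-2-[2-hydroxy-3-(3-methylbut-2-enyl)-4-(triisopropylsilyloxy)phenyl]-2-(triethylsilyloxy)propanoate | Oc1c([C@@](C(=O)OC)(O[Si](CC)(CC)CC)COc2cc(OCOC)c(CC=C(C)C)c(OCOC)c2Br)ccc(O[Si](C(C)C)(C(C)C)C(C)C)c1CC=C(C)C | intermediate
34 | methyl (2R)-3-ArO-2-[2-methoxy-3-(3-methylbut-2-enyl)-4-(triisopropylsilyloxy)phenyl]-2-(triethylsilyloxy)propanoate | COc1c([C@@](C(=O)OC)(O[Si](CC)(CC)CC)COc2cc(OCOC)c(CC=C(C)C)c(OCOC)c2Br)ccc(O[Si](C(C)C)(C(C)C)C(C)C)c1CC=C(C)C | intermediate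
35 | aryllithium from 34 (lithium in place of bromine on ring A) | COc1c([C@@](C(=O)OC)(O[Si](CC)(CC)CC)COc2cc(OCOC)c(CC=C(C)C)c(OCOC)c2[Li])ccc(O[Si](C(C)C)(C(C)C)C(C)C)c1CC=C(C)C | intermediate
36 | (3R)-2'-methoxy-5,7-bis(methoxymethoxy)-6,3'-bis(3-methylbut-2-enyl)-3-(triethylsilyloxy)-4'-(triisopropylsilyloxy)isoflavanone | COc1c([C@@]2(O[Si](CC)(CC)CC)COc3cc(OCOC)c(CC=C(C)C)c(OCOC)c3C2=O)ccc(O[Si](C(C)C)(C(C)C)C(C)C)c1CC=C(C)C | intermediate
37 | (3R)-4'-hydroxy-2'-methoxy-5,7-bis(methoxymethoxy)-6,3'-bis(3-methylbut-2-enyl)-3-(triethylsilyloxy)isoflavanone | COc1c([C@@]2(O[Si](CC)(CC)CC)COc3cc(OCOC)c(CC=C(C)C)c(OCOC)c3C2=O)ccc(O)c1CC=C(C)C | intermediate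
38 | (3R)-3,5,7-trihydroxy-3-[4-hydroxy-2-methoxy-3-(3-methylbut-2-enyl)phenyl]-6-(3-methylbut-2-enyl)chroman-4-one | COc1c([C@@]2(O)COc3cc(O)c(CC=C(C)C)c(O)c3C2=O)ccc(O)c1CC=C(C)C | target

## Step count and least certain steps

Total: 18 steps. Longest linear sequence: 15 steps (steps 1–6, 8–12, 15–18); steps 7 and 13–14 are side branches.

**Step 15 (key step).** The most likely failure is oligomerisation of the vinylketene, which is unsubstituted at its ketene carbon, or its capture by the product phenol before the alkyne adds. The crowded quaternary substituent slows the cycloaddition, and the new phenol may also lose methanol by lactonising onto the neighbouring ester. Fallback: the same vinylketene is made by dehydrochlorination at low temperature, not by ring opening. It sets out from 16 and comes back at 29. The thioester 16 is reduced with i-Bu2AlH at −78 °C to methyl (2R)-2-(ArO-methyl)-4-oxo-2-(triethylsilyloxy)butanoate F1. A Wittig reaction with allyl (triphenylphosphoranylidene)acetate gives the (E)-enoate F2. Pd(PPh3)4 and morpholine release the (E)-enoic acid F3, and 1-chloro-N,N,2-trimethylprop-1-en-1-amine converts it into the enoyl chloride F4. Et3N at 0 °C in the presence of excess 28 removes HCl from the γ-carbon and the acyl group to give 29, which is consumed as it forms; brief warming then carries 30 through 31 and 32 to 33.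

**Step 8.** The most likely failure is loss of facial selectivity through competing chelation of copper by the aryloxy oxygen, or Lewis acid-induced Friedel–Crafts closure of the ketone onto the free ortho carbon of the electron-rich ring. Fallback: it sets out from 10 and comes back at 15. Enolate 12 (from 11 and LDA) is added to 10 at −78 °C without any Lewis acid, giving the racemic adduct F5, and the enantiomers are separated by preparative chromatography on a chiral stationary phase.

**Step 11.** The most likely failure is dimerisation of the hindered aldoketene, or β-elimination of the silyloxy group from the acyl intermediate, before the ynol ether adds. Fallback: a keteniminium–acetylene cycloaddition replaces the ketene and makes the transposition unnecessary. It sets out from 17 and comes back at 23. Acid 17 is coupled with dimethylamine (EDC, HOBt) to the dimethylamide F6. Tf2O and 2,4,6-collidine convert it into the keteniminium triflate F7, which adds acetylene in a [2+2] reaction to give the cyclobuteniminium triflate F8. Aqueous NaHCO3 hydrolyses F8 to 23.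

**Step 6.** The most likely failure is base-induced self-condensation of the bromo keto ester or of 10, and hydrate formation that complicates the next step. Fallback: it sets out from 8 and comes back at 10. The phenoxide of 8 opens methyl oxirane-2-carboxylate at its methylene carbon (K2CO3, DMF, 60 °C) to give methyl 3-ArO-2-hydroxypropanoate F9, which Dess–Martin periodinane oxidises to 10 under neutral conditions.

**Step 17.** The most likely failure is protonation of aryllithium 35, or its slow addition to the congested ester, with competing attack of the alkyllithium on that ester. Fallback: a chromium-mediated closure onto an aldehyde replaces the organolithium acylation. It sets out from 34 and comes back at 36. i-Bu2AlH at −78 °C reduces 34 to the aldehyde F10. CrCl2 with catalytic NiCl2 in DMF closes the ring by an intramolecular Nozaki–Hiyama–Kishi reaction to the C4 alcohol F11 (either C4 epimer), and Dess–Martin periodinane oxidises F11 to 36.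

## Further compounds

F1 | step 15 | methyl (2R)-2-(ArO-methyl)-4-oxo-2-(triethylsilyloxy)butanoate | O=CC[C@@](C(=O)OC)(O[Si](CC)(CC)CC)COc1cc(OCOC)c(CC=C(C)C)c(OCOC)c1Br
F2 | step 15 | 6-methyl 1-(prop-2-enyl) (2E,5R)-5-(ArO-methyl)-5-(triethylsilyloxy)hex-2-enedioate | C=CCOC(=O)/C=C/C[C@@](C(=O)OC)(O[Si](CC)(CC)CC)COc1cc(OCOC)c(CC=C(C)C)c(OCOC)c1Br
F3 | step 15 | (2E,5R)-5-(ArO-methyl)-6-methoxy-6-oxo-5-(triethylsilyloxy)hex-2-enoic acid | OC(=O)/C=C/C[C@@](C(=O)OC)(O[Si](CC)(CC)CC)COc1cc(OCOC)c(CC=C(C)C)c(OCOC)c1Br
F4 | step 15 | methyl (2R,4E)-2-(ArO-methyl)-6-chloro-6-oxo-2-(triethylsilyloxy)hex-4-enoate | ClC(=O)/C=C/C[C@@](C(=O)OC)(O[Si](CC)(CC)CC)COc1cc(OCOC)c(CC=C(C)C)c(OCOC)c1Br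
F5 | step 8 | racemic methyl 2-(ArO-methyl)-4-(tert-butylsulfanyl)-2-hydroxy-4-oxobutanoate | CC(C)(C)SC(=O)CC(O)(C(=O)OC)COc1cc(OCOC)c(CC=C(C)C)c(OCOC)c1Br
F6 | step 11 | methyl (2R)-2-(ArO-methyl)-4-(dimethylamino)-4-oxo-2-(triethylsilyloxy)butanoate | CN(C)C(=O)C[C@@](C(=O)OC)(O[Si](CC)(CC)CC)COc1cc(OCOC)c(CC=C(C)C)c(OCOC)c1Br
F7 | step 11 | keteniminium trifluoromethanesulfonate from F6 | C[N+](C)=C=C[C@@](C(=O)OC)(O[Si](CC)(CC)CC)COc1cc(OCOC)c(CC=C(C)C)c(OCOC)c1Br.[O-]S(=O)(=O)C(F)(F)F
F8 | step 11 | N,N-dimethylcyclobut-2-en-1-iminium trifluoromethanesulfonate bearing the C3 substituent on ring carbon 4 | C[N+](C)=C1C=CC1[C@@](C(=O)OC)(O[Si](CC)(CC)CC)COc2cc(OCOC)c(CC=C(C)C)c(OCOC)c2Br.[O-]S(=O)(=O)C(F)(F)F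
F9 | step 6 | methyl 3-ArO-2-hydroxypropanoate (racemic) | COC(=O)C(O)COc1cc(OCOC)c(CC=C(C)C)c(OCOC)c1Br
F10 | step 17 | (2R)-3-ArO-2-[2-methoxy-3-(3-methylbut-2-enyl)-4-(triisopropylsilyloxy)phenyl]-2-(triethylsilyloxy)propanal | COc1c([C@@](C=O)(O[Si](CC)(CC)CC)COc2cc(OCOC)c(CC=C(C)C)c(OCOC)c2Br)ccc(O[Si](C(C)C)(C(C)C)C(C)C)c1CC=C(C)C
F11 | step 17 | (3R)-4-hydroxy-2'-methoxy-5,7-bis(methoxymethoxy)-6,3'-bis(3-methylbut-2-enyl)-3-(triethylsilyloxy)-4'-(triisopropylsilyloxy)isoflavan, either C4 epimer | COc1c([C@@]2(O[Si](CC)(CC)CC)COc3cc(OCOC)c(CC=C(C)C)c(OCOC)c3C2O)ccc(O[Si](C(C)C)(C(C)C)C(C)C)c1CC=C(C)C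
A1 | alternative 1 | (E)-3-[6-(tert-butyldimethylsilyloxy)-2,4-bis(methoxymethoxy)-3-(3-methylbut-2-enyl)phenyl]-2-[2-methoxy-4-(methoxymethoxy)-3-(3-methylbut-2-enyl)phenyl]prop-2-en-1-ol, aryl groups cis | COc1c(/C(CO)=C\c2c(O[Si](C)(C)C(C)(C)C)cc(OCOC)c(CC=C(C)C)c2OCOC)ccc(OCOC)c1CC=C(C)C
A2 | alternative 1 | cis-2,3-diaryl-2-(hydroxymethyl)oxirane from A1 with the C3 oxygen configuration of the target | COc1c([C@@]2(O[C@@H]2c3c(O[Si](C)(C)C(C)(C)C)cc(OCOC)c(CC=C(C)C)c3OCOC)CO)ccc(OCOC)c1CC=C(C)C
A3 | alternative 2 | 1-[2-fluoro-4,6-bis(methoxymethoxy)-5-(3-methylbut-2-enyl)phenyl]-3-hydroxy-2-[2-methoxy-4-(methoxymethoxy)-3-(3-methylbut-2-enyl)phenyl]-2-(methoxymethoxy)propan-1-one, C2 configured as in the target | COc1c([C@@](OCOC)(CO)C(=O)c2c(F)cc(OCOC)c(CC=C(C)C)c2OCOC)ccc(OCOC)c1CC=C(C)C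
A4 | alternative 2 | (3R)-2'-methoxy-3,5,7,4'-tetrakis(methoxymethoxy)-6,3'-bis(3-methylbut-2-enyl)isoflavanone | COc1c([C@@]2(OCOC)COc3cc(OCOC)c(CC=C(C)C)c(OCOC)c3C2=O)ccc(OCOC)c1CC=C(C)C
A5 | alternative 3 | 2-{2-[2-methoxy-4-(methoxymethoxy)-3-(3-methylbut-2-enyl)phenyl]-2-oxoethoxy}-4,6-bis(methoxymethoxy)-5-(3-methylbut-2-enyl)benzaldehyde | COc1c(C(=O)COc2cc(OCOC)c(CC=C(C)C)c(OCOC)c2C=O)ccc(OCOC)c1CC=C(C)C
A6 | alternative 3 | (3R)-3-hydroxy-2'-methoxy-5,7,4'-tris(methoxymethoxy)-6,3'-bis(3-methylbut-2-enyl)isoflavanone | COc1c([C@@]2(O)COc3cc(OCOC)c(CC=C(C)C)c(OCOC)c3C2=O)ccc(OCOC)c1CC=C(C)C
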